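The target is divided inside ring A of unit 2, not at the biaryl bond. That ring is a pentasubstituted benzene (only C8 bears H) with three unlike oxygens, C5–OH, C7–OMe and C8a–O1, and with C6, between OH and OMe, bonded to C3' of unit 1. One photochemical Wolff/Danheiser benzannulation builds it from two enantiopure halves: an (S)-2-aryl-2,3-dihydropyran-4-one carrying a diazoacetyl group on its enol-ether carbon, and an (S)-flavanone carrying a methoxyethynyl group on C3'. Four C–C bonds form, the aryl–alkyne bond becomes the biaryl bond, and no oxygen needs later differentiation. The two remaining phenols travel as benzyl ethers, so one hydrogenolysis finishes the synthesis.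

Key step: step 10

Assumption: the C6–C3' axis is taken as freely equilibrating because the target defines no axial descriptor, and the ligand antipodes named in steps 2 and 7 are those expected, by analogy with aromatic aldehydes and cyclic enones, to give the S centres.

Step 1
Reactants: 1 methyl 2,4-dioxopentanoate
Product: 2 methyl (2Z)-2,4-bis(trimethylsilyloxy)penta-2,4-dienoate
Conditions: TMSOTf (2.3 equiv), Et3N (3 equiv), Et2O, 0 °C to rt; ammonium salt layer removed, diene used directly
Reagents that add atoms: trimethylsilyl triflate, C[Si](C)(C)OS(=O)(=O)C(F)(F)F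
Why: Soft enolisation with a silyl triflate and a tertiary amine is the usual way from 1,3-dicarbonyl compounds to 1,3-bis(silyloxy)dienes; it silylates the enolised 2-oxo group first and then the methyl ketone, and a single regioisomer is expected because only the methyl group can still lose a proton.

Step 2
Reactants: 2 methyl (2Z)-2,4-bis(trimethylsilyloxy)penta-2,4-dienoate; 3 4-(benzyloxy)benzaldehyde
Product: 5 methyl (2S)-2-[4-(benzyloxy)phenyl]-4-oxo-3,4-dihydro-2H-pyran-6-carboxylate, via silylated aldol adduct 4 (not isolated)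
Conditions: Ti(OiPr)4 (10 mol %), (S)-BINOL (20 mol %), 4 Å MS, Et2O, −20 °C to rt; then TFA (cat.), CH2Cl2, 0 °C
Reagents that add atoms: none
Why: This is a formal hetero-Diels–Alder reaction run as a catalytic asymmetric Mukaiyama aldol addition followed by acid cyclocondensation, in which the BINOL–titanium Lewis acid binds the aldehyde and leaves its Si face open to the CH2 terminus of 2, setting C2 as S, and TFA then closes the O1–C6 bond with loss of both silyl groups without touching that centre.

Step 3
Reactants: 5 methyl (2S)-2-[4-(benzyloxy)phenyl]-4-oxo-3,4-dihydro-2H-pyran-6-carboxylate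
Product: 7 (2S)-2-[4-(benzyloxy)phenyl]-4-oxo-3,4-dihydro-2H-pyran-6-carboxylic acid, via trimethylstannyl ester 6 (not isolated)
Conditions: Me3SnOH (4 equiv), ClCH2CH2Cl, 60 °C; then dilute aq. HCl wash
Reagents that add atoms: trimethyltin hydroxide, C[Sn](C)(C)O (supplies the oxygen that replaces OMe and the tin group of 6)
Why: Tin hydroxide ester cleavage works under almost neutral conditions through a stannyl ester, which avoids the hydroxide-induced ring opening and retro-oxa-Michael racemisation that threaten this vinylogous ester.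

Step 4
Reactants: 7 (2S)-2-[4-(benzyloxy)phenyl]-4-oxo-3,4-dihydro-2H-pyran-6-carboxylic acid
Product: 9 (2S)-2-[4-(benzyloxy)phenyl]-6-(diazoacetyl)-2,3-dihydro-4H-pyran-4-one, via acid chloride 8 (not isolated)
Conditions: Me2C=C(Cl)NMe2 (1.1 equiv), CH2Cl2, 0 °C; then TMSCHN2 (1.5 equiv), THF–MeCN, 0 °C, dark
Reagents that add atoms: (trimethylsilyl)diazomethane, C[Si](C)(C)C=[N+]=[N-]; 1-chloro-N,N,2-trimethylprop-1-en-1-amine, CC(C)=C(Cl)N(C)C (chlorine of 8 only)
Why: In this Arndt–Eistert-type acylation of a diazoalkane the chloroenamine forms the acid chloride without free acid or base, and the bulky silyl diazomethane should attack the acyl chloride faster than it adds as a dipole across the trisubstituted, oxygen-bearing C5=C6 bond, after which chloride removes silicon.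

Step 5
Reactants: 10 2',6'-dihydroxy-4'-methoxyacetophenone
Product: 11 2'-(benzyloxy)-6'-hydroxy-4'-methoxyacetophenone
Conditions: BnBr (1.05 equiv), K2CO3 (1.1 equiv), acetone, reflux
Reagents that add atoms: benzyl bromide, BrCc1ccccc1
Why: In this Williamson ether synthesis the two hydroxyls are equivalent, so only one monoether exists, and the remaining hydroxyl is held in a hydrogen bond to the ketone, so the reaction should stop there.

Step 6
Reactants: 11 2'-(benzyloxy)-6'-hydroxy-4'-methoxyacetophenone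
Product: 13 5-(benzyloxy)-7-methoxy-4H-chromen-4-one, via enaminone 12 (not isolated)
Conditions: Me2NCH(OMe)2 (2 equiv), toluene, 95 °C; concentrate; conc. HCl, CH2Cl2, rt to 40 °C
Reagents that add atoms: N,N-dimethylformamide dimethyl acetal, COC(OC)N(C)C
Why: This is the standard enaminone route to 2,3-unsubstituted chromones, in which the acetyl group condenses with the amide acetal and acid then drives addition of the phenol and loss of dimethylamine.

Step 7
Reactants: 13 5-(benzyloxy)-7-methoxy-4H-chromen-4-one; 14 (3-bromo-4-methoxyphenyl)boronic acid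
Product: 15 (2S)-5-(benzyloxy)-2-(3-bromo-4-methoxyphenyl)-7-methoxychroman-4-one
Conditions: [Rh(OH)(cod)]2 (1.5 mol %), (S)-MeO-F12-BIPHEP [(S)-2,2'-bis{bis(3,4,5-trifluorophenyl)phosphino}-6,6'-dimethoxybiphenyl] (3.3 mol %), 14 (1.5 equiv), toluene with a little H2O, 25–40 °C
Reagents that add atoms: none
Why: The Hayashi–Miyaura asymmetric 1,4-addition is established for chromones, 5,7-dioxygenated ones included; the (S)-biaryl diphosphine steers the aryl–rhodium species to the Re face of C2 and sets it as S, the base-free medium prevents opening to the chalcone, and the C–Br bond is inert to monovalent rhodium.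

Step 8
Reactants: 16 2-chloro-1,1-dimethoxyethane (chloroacetaldehyde dimethyl acetal)
Product: 18 tributyl(methoxyethynyl)stannane, via lithium methoxyacetylide 17 (not isolated)
Conditions: Et2NH (3.3 equiv), n-BuLi (3.2 equiv), THF, 0 °C; 16, 0 °C; Bu3SnCl (0.95 equiv), −78 °C to rt; aqueous work-up
Reagents that add atoms: tributyltin chloride, CCCC[Sn](Cl)(CCCC)CCCC; n-butyllithium, [Li]CCCC (lithium of 17 only)
Why: Base-induced loss of HCl and then of methanol from the chloroacetal gives methoxyacetylene, the third equivalent of amide deprotonates it, and the lithium acetylide is stannylated at carbon, which is the usual elimination–metalation route to alkoxyethynyl metals.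

Step 9
Reactants: 15 (2S)-5-(benzyloxy)-2-(3-bromo-4-methoxyphenyl)-7-methoxychroman-4-one; 18 tributyl(methoxyethynyl)stannane
Product: 19 (2S)-5-(benzyloxy)-7-methoxy-2-[4-methoxy-3-(methoxyethynyl)phenyl]chroman-4-one
Conditions: Pd(PPh3)4 (5 mol %), 18 (1.3 equiv), toluene, 90 °C, argon; chromatography on Et3N-deactivated silica
Reagents that add atoms: none
Why: In this Stille coupling zerovalent palladium inserts into the only C–Br bond and tin transfers its alkynyl group, the fastest-migrating ligand, under neutral conditions that spare C2, while a methyl ynol ether has no β-hydrogen for retro-ene loss at this temperature.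

Step 10
Reactants: 9 (2S)-2-[4-(benzyloxy)phenyl]-6-(diazoacetyl)-2,3-dihydro-4H-pyran-4-one; 19 (2S)-5-(benzyloxy)-7-methoxy-2-[4-methoxy-3-(methoxyethynyl)phenyl]chroman-4-one
Product: 24 (2S)-5-(benzyloxy)-2-{3-[(2S)-2-(4-(benzyloxy)phenyl)-5-hydroxy-7-methoxy-4-oxochroman-6-yl]-4-methoxyphenyl}-7-methoxychroman-4-one, via vinylketene 20 (not isolated), via vinylcyclobutenone 21 (not isolated), via dienylketene 22 (not isolated), via cyclohexadienone 23 (not isolated)
Conditions: 19 (1.0 equiv), degassed ClCH2CH2Cl, 450 nm LEDs, 20 °C, 9 (1.5 equiv) added over 4 h; then dark, 80 °C, 3 h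
Reagents that add atoms: none
Why: Visible light excites only the diazoketone of 9, N2 leaves and pyranone C6 migrates to the carbene carbon (Wolff rearrangement, C8–C8a) to give vinylketene 20, whose electrophilic carbonyl carbon is attacked by the nucleophilic, aryl-bearing carbon of ynol ether 19 in a [2+2] cycloaddition (C5–C6 and C7–C8) that gives cyclobutenone 21. At 80 °C 21 opens by four-electron electrocyclic cleavage of its C(=O)–CH bond to dienylketene 22, ring A then closes by a six-electron disrotatory electrocyclisation of the ketene carbon onto the pyranone α-carbon (C5–C4a), and dienone 23 enolises to a phenol hydrogen-bonded to C4=O. The closest known reaction is the Danheiser benzannulation in its diazoketone form, in which unsaturated α-diazoketones and alkoxyalkynes give resorcinol monoethers. No lasting stereocentre is created, since the sp3 ring carbons of 21 and 23 are transient, and the two S centres lie away from the reacting atoms and meet only neutral conditions. The step needs regioselectivity in the [2+2] event, secured by the O–C≡C polarisation of 19 that places the aryl group next to the new OH, and it needs selective excitation, secured by a wavelength at which flavanone, enone and ynol ether should not absorb. Slow addition of 9 keeps diazoketone and ketene dilute, which should limit ketene dimerisation, dipolar addition of the diazo group to 19 and acylation of the hindered, chelated phenol of 24.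

Step 11
Reactants: 24 (2S)-5-(benzyloxy)-2-{3-[(2S)-2-(4-(benzyloxy)phenyl)-5-hydroxy-7-methoxy-4-oxochroman-6-yl]-4-methoxyphenyl}-7-methoxychroman-4-one
Product: 25 (2S)-5-hydroxy-2-{3-[(2S)-5-hydroxy-2-(4-hydroxyphenyl)-7-methoxy-4-oxochroman-6-yl]-4-methoxyphenyl}-7-methoxychroman-4-one (CNP0150873.1)
Conditions: H2 (1 atm), Pd/C (10 wt %), EtOAc–MeOH, rt
Reagents that add atoms: none
Why: Catalytic hydrogenolysis cleaves both aryl benzyl ethers in a neutral medium, so with neither Lewis acid nor base present the three methyl ethers and the two C2 centres, which are prone to retro-oxa-Michael opening, should remain untouched.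

Compound list
1 | methyl 2,4-dioxopentanoate | COC(=O)C(=O)CC(C)=O | starting material
2 | methyl (2Z)-2,4-bis(trimethylsilyloxy)penta-2,4-dienoate | COC(=O)/C(O[Si](C)(C)C)=C/C(=C)O[Si](C)(C)C | intermediate
3 | 4-(benzyloxy)benzaldehyde | O=Cc1ccc(OCc2ccccc2)cc1 | starting material
4 | methyl (2Z,6S)-6-[4-(benzyloxy)phenyl]-4-oxo-2,6-bis(trimethylsilyloxy)hex-2-enoate (not isolated) | COC(=O)/C(O[Si](C)(C)C)=C/C(=O)C[C@H](O[Si](C)(C)C)c1ccc(OCc2ccccc2)cc1 | intermediate
5 | methyl (2S)-2-[4-(benzyloxy)phenyl]-4-oxo-3,4-dihydro-2H-pyran-6-carboxylate | COC(=O)C1=CC(=O)C[C@@H](c2ccc(OCc3ccccc3)cc2)O1 | intermediate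
6 | trimethylstannyl (2S)-2-[4-(benzyloxy)phenyl]-4-oxo-3,4-dihydro-2H-pyran-6-carboxylate (not isolated) | C[Sn](C)(C)OC(=O)C1=CC(=O)C[C@@H](c2ccc(OCc3ccccc3)cc2)O1 | intermediate
7 | (2S)-2-[4-(benzyloxy)phenyl]-4-oxo-3,4-dihydro-2H-pyran-6-carboxylic acid | OC(=O)C1=CC(=O)C[C@@H](c2ccc(OCc3ccccc3)cc2)O1 | intermediate
8 | (2S)-2-[4-(benzyloxy)phenyl]-4-oxo-3,4-dihydro-2H-pyran-6-carbonyl chloride (not isolated) | ClC(=O)C1=CC(=O)C[C@@H](c2ccc(OCc3ccccc3)cc2)O1 | intermediate
9 | (2S)-2-[4-(benzyloxy)phenyl]-6-(diazoacetyl)-2,3-dihydro-4H-pyran-4-one | [N-]=[N+]=CC(=O)C1=CC(=O)C[C@@H](c2ccc(OCc3ccccc3)cc2)O1 | intermediate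
10 | 2',6'-dihydroxy-4'-methoxyacetophenone | CC(=O)c1c(O)cc(OC)cc1O | starting material
11 | 2'-(benzyloxy)-6'-hydroxy-4'-methoxyacetophenone | CC(=O)c1c(O)cc(OC)cc1OCc1ccccc1 | intermediate
12 | (E)-1-[2-(benzyloxy)-6-hydroxy-4-methoxyphenyl]-3-(dimethylamino)prop-2-en-1-one (not isolated) | CN(C)/C=C/C(=O)c1c(O)cc(OC)cc1OCc1ccccc1 | intermediate
13 | 5-(benzyloxy)-7-methoxy-4H-chromen-4-one | COc1cc(OCc3ccccc3)c2c(c1)occc2=O | intermediate
14 | (3-bromo-4-methoxyphenyl)boronic acid | COc1ccc(B(O)O)cc1Br | starting material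
15 | (2S)-5-(benzyloxy)-2-(3-bromo-4-methoxyphenyl)-7-methoxychroman-4-one | COc1cc(OCc3ccccc3)c2c(c1)O[C@H](c1ccc(OC)c(Br)c1)CC2=O | intermediate
16 | 2-chloro-1,1-dimethoxyethane | COC(CCl)OC | starting material
17 | lithium methoxyacetylide (not isolated) | [Li+].[C-]#COC | intermediate
18 | tributyl(methoxyethynyl)stannane | CCCC[Sn](CCCC)(CCCC)C#COC | intermediate
19 | (2S)-5-(benzyloxy)-7-methoxy-2-[4-methoxy-3-(methoxyethynyl)phenyl]chroman-4-one | COc1cc(OCc3ccccc3)c2c(c1)O[C@H](c1ccc(OC)c(C#COC)c1)CC2=O | intermediate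
20 | (2S)-2-[4-(benzyloxy)phenyl]-6-(2-oxoethenyl)-2,3-dihydro-4H-pyran-4-one, vinylketene (not isolated) | O=C=CC1=CC(=O)C[C@@H](c2ccc(OCc3ccccc3)cc2)O1 | intermediate
21 | 3-methoxycyclobut-2-en-1-one bearing C3' of the unit 1 flavanone on C2 and C6 of the (S)-pyranone on C4, both epimers at C4 (not isolated) | COc1cc(OCc3ccccc3)c2c(c1)O[C@H](c1ccc(OC)c(C3=C(OC)C(C4=CC(=O)C[C@@H](c5ccc(OCc6ccccc6)cc5)O4)C3=O)c1)CC2=O | intermediate
22 | dienylketene O=C=C(aryl)–C(OMe)=CH–(pyranon-6-yl) with the ketenyl and pyranonyl groups cis (not isolated) | COc1cc(OCc3ccccc3)c2c(c1)O[C@H](c1ccc(OC)c(C(=C=O)/C(OC)=C\C3=CC(=O)C[C@@H](c4ccc(OCc5ccccc5)cc4)O3)c1)CC2=O | intermediate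
23 | 4a-H cyclohexadienone tautomer of 24, both epimers at C4a (not isolated) | COc1cc(OCc3ccccc3)c2c(c1)O[C@H](c1ccc(OC)c(C3=C(OC)C=C4O[C@H](c5ccc(OCc6ccccc6)cc5)CC(=O)C4C3=O)c1)CC2=O | intermediate
24 | (2S)-5-(benzyloxy)-2-{3-[(2S)-2-(4-(benzyloxy)phenyl)-5-hydroxy-7-methoxy-4-oxochroman-6-yl]-4-methoxyphenyl}-7-methoxychroman-4-one | COc1cc(OCc3ccccc3)c2c(c1)O[C@H](c1ccc(OC)c(-c3c(OC)cc4c(c3O)C(=O)C[C@@H](c3ccc(OCc5ccccc5)cc3)O4)c1)CC2=O | intermediate
25 | (2S)-5-hydroxy-2-{3-[(2S)-5-hydroxy-2-(4-hydroxyphenyl)-7-methoxy-4-oxochroman-6-yl]-4-methoxyphenyl}-7-methoxychroman-4-one | COc1cc(O)c2c(c1)O[C@H](c1ccc(OC)c(-c3c(OC)cc4c(c3O)C(=O)C[C@@H](c3ccc(O)cc3)O4)c1)CC2=O | target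

Total step count: 11. Longest linear sequence: 6 steps (1, 2, 3, 4, 10, 11, or equally 5, 6, 7, 9, 10, 11).

Steps most likely to fail

Step 10. Capture of the ketene at the hindered, aryl-bearing alkyne carbon may be slower than ketene dimerisation or dipolar addition of the diazo group to the ynol ether. The thermal opening and closure may also stall.
- The fallback gives up the ring construction for a biaryl coupling. It sets out from 15 and 13 and returns at 25.
- Miyaura borylation of 15 (B2pin2, PdCl2(dppf), KOAc, dioxane, 80 °C) gives the unit 1 pinacol boronate F1.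
- Chromone 13 and (4-benzyloxyphenyl)boronic acid, under the conditions of step 7, give (2S)-5-(benzyloxy)-2-[4-(benzyloxy)phenyl]-7-methoxychroman-4-one F2.
- Iodination of F2 with BnMe3N·ICl2 and CaCO3 in CH2Cl2–MeOH gives the 6-iodoflavanone F3, to be separated from any 8-iodo isomer.
- Suzuki–Miyaura coupling of F1 with F3 (Pd(OAc)2, SPhos, K3PO4, toluene–H2O, 60 °C) gives the tribenzyl bis-flavanone F4.
- Hydrogenolysis of F4 under the conditions of step 11 gives 25.

Step 2. The ester-deactivated diene may add only slowly to the electron-rich aldehyde, which lets an uncatalysed or silyl-cation-promoted background reaction erode facial selectivity.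
- The fallback sets the carbinol centre first and attaches the oxalyl unit afterwards. It sets out from 3 and returns at 5.
- Claisen–Schmidt condensation of 3 with acetone (aq. NaOH) gives (E)-4-[4-(benzyloxy)phenyl]but-3-en-2-one F5.
- Copper-catalysed asymmetric conjugate borylation (CuCl, NaOt-Bu, a Josiphos ligand of the antipode giving S, B2pin2, MeOH, THF) gives the (S)-β-boryl ketone F6.
- Oxidation with retention (NaBO3·4H2O) gives (S)-4-[4-(benzyloxy)phenyl]-4-hydroxybutan-2-one F7.
- Silylation (TBSCl, imidazole, DMF) gives the silyl ether F8.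
- Kinetic Claisen condensation at the methyl group with dimethyl oxalate (LiHMDS, THF, −78 °C) gives the enolised diketo ester F9.
- TFA in CH2Cl2 removes silicon and closes the ring by cyclodehydration to 5.

Step 9. Oxidative addition into the electron-rich, ortho-methoxy aryl bromide may be slow enough to need prolonged heating, during which the ynol ether may hydrate or oligomerise. Material may also be lost on silica.
- The fallback changes both coupling partners so that the bond forms at room temperature. It sets out from 15 and 17 and returns at 19.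
- Aromatic Finkelstein exchange on 15 (CuI, NaI, trans-N,N'-dimethylcyclohexane-1,2-diamine, dioxane, 110 °C) gives the (S)-3'-iodoflavanone F10.
- Acetylide 17, made as in step 8, is transmetalated with ZnCl2 to methoxyethynylzinc chloride F11.
- Negishi coupling of F10 with F11 (Pd(PPh3)4, THF, rt) gives 19.

Further compounds
F1 | step 10 | (2S)-5-(benzyloxy)-7-methoxy-2-[4-methoxy-3-(4,4,5,5-tetramethyl-1,3,2-dioxaborolan-2-yl)phenyl]chroman-4-one | COc1cc(OCc3ccccc3)c2c(c1)O[C@H](c1ccc(OC)c(B3OC(C)(C)C(C)(C)O3)c1)CC2=O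
F2 | step 10 | (2S)-5-(benzyloxy)-2-[4-(benzyloxy)phenyl]-7-methoxychroman-4-one | COc1cc(OCc3ccccc3)c2c(c1)O[C@H](c1ccc(OCc3ccccc3)cc1)CC2=O
F3 | step 10 | (2S)-5-(benzyloxy)-2-[4-(benzyloxy)phenyl]-6-iodo-7-methoxychroman-4-one | COc1cc2c(c(OCc3ccccc3)c1I)C(=O)C[C@@H](c1ccc(OCc3ccccc3)cc1)O2
F4 | step 10 | (2S)-5-(benzyloxy)-2-{3-[(2S)-5-(benzyloxy)-2-(4-(benzyloxy)phenyl)-7-methoxy-4-oxochroman-6-yl]-4-methoxyphenyl}-7-methoxychroman-4-one | COc1cc(OCc3ccccc3)c2c(c1)O[C@H](c1ccc(OC)c(-c3c(OC)cc4c(c3OCc6ccccc6)C(=O)C[C@@H](c7ccc(OCc5ccccc5)cc7)O4)c1)CC2=O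
F5 | step 2 | (E)-4-[4-(benzyloxy)phenyl]but-3-en-2-one | CC(=O)/C=C/c1ccc(OCc2ccccc2)cc1
F6 | step 2 | (S)-4-[4-(benzyloxy)phenyl]-4-(4,4,5,5-tetramethyl-1,3,2-dioxaborolan-2-yl)butan-2-one | CC(=O)C[C@H](B1OC(C)(C)C(C)(C)O1)c1ccc(OCc2ccccc2)cc1
F7 | step 2 | (S)-4-[4-(benzyloxy)phenyl]-4-hydroxybutan-2-one | CC(=O)C[C@H](O)c1ccc(OCc2ccccc2)cc1
F8 | step 2 | (S)-4-[4-(benzyloxy)phenyl]-4-(tert-butyldimethylsilyloxy)butan-2-one | CC(=O)C[C@H](O[Si](C)(C)C(C)(C)C)c1ccc(OCc2ccccc2)cc1
F9 | step 2 | methyl (2Z,6S)-6-[4-(benzyloxy)phenyl]-6-(tert-butyldimethylsilyloxy)-2-hydroxy-4-oxohex-2-enoate | COC(=O)/C(O)=C/C(=O)C[C@H](O[Si](C)(C)C(C)(C)C)c1ccc(OCc2ccccc2)cc1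
F10 | step 9 | (2S)-5-(benzyloxy)-2-(3-iodo-4-methoxyphenyl)-7-methoxychroman-4-one | COc1cc(OCc3ccccc3)c2c(c1)O[C@H](c1ccc(OC)c(I)c1)CC2=O
F11 | step 9 | methoxyethynylzinc chloride | COC#C[Zn]Cl
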